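**Dihydrotetrachlorizine (17) by a chelation-directed propargyl Claisen rearrangement to an angular chromene**

Remarks on the chemistry:
- Compounds 9, 10 and 14 are racemic. The target has no stereocentre, so no enantiocontrol is sought; one enantiomer is drawn only to fix connectivity.
- Compounds 16 and 17 are written as open-chain hydroxy ketones, which are assumed to be favoured over their cyclic 2-hydroxychroman hemiketal tautomers.

Numbering used throughout:
- 1: 4,5-dichloro-1H-pyrrole-2-carboxylic acid
- 2: its acid chloride
- 3: resorcinol
- 4: 2,4-dihydroxyphenyl dichloropyrrolyl ketone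
- 5: pyrrole-2-carbaldehyde
- 6: 4,5-dichloropyrrole-2-carbaldehyde
- 7: N-tosyl derivative of 6
- 8: ethynylmagnesium bromide
- 9: propargylic alcohol
- 10: 4-O-propargylic ether (Claisen precursor)
- 11: allenyl dienone
- 12: allenyl phenol
- 13: ortho-quinone methide
- 14: 2H-chromene
- 15: 4H-chromene
- 16: N-tosyl diketone
- 17: dihydrotetrachlorizine

## Analysis of the target

Compound 17 has no stereocentre and no saturated ring. It is a benzene ring placed between two 4,5-dichloropyrrol-2-yl ketones. The benzene ring is 1,2,3,4-tetrasubstituted: C1 carries the diaryl ketone, C2 and C4 carry free hydroxyls, and C3, between the two oxygens, carries the CH2–CH2–C(=O) chain that ends in the second dichloropyrrole. C5 and C6 are unsubstituted. The sensitive groups are the four C–Cl bonds (hydrogenolysis, dissolving metals, halogen–metal exchange), the two acidic pyrrole N–H groups, the electron-rich resorcinol ring and the two ketones, one of which is enolizable. The synthesis is hard for three reasons. The chain must go to C3, the most crowded position of the resorcinol, and not to the open C5. The two pyrrolyl ketones are chemically alike yet must be built one after the other. Neither reducing nor chlorinating reagents can be used once the rings are assembled. The strategy rests on one relation in the chain: the ketone carbon, the two CH2 groups, arene C3, arene C4 and the C4 oxygen form a latent six-membered ring. Closing this ring on paper with loss of water gives a 2-pyrrolyl-4H-chromene fused across C3 and the C4 oxygen. That cyclic enol ether is the double-bond isomer of the 2H-chromene that a propargyl Claisen rearrangement delivers with the C3 carbon–carbon bond already in place.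

## Retrosynthetic reasoning

**17 from 16.** The last bond cut is the N–S bond of a sulfonyl group on the pyrrole of the alkyl ketone. The group is kept to the end because it is needed in the key step. It is easy to remove only once the pyrrole carries the acyl group, since the acylpyrrolide is then a good leaving group from sulfur.

**16 from 15.** The alkyl ketone and the C4 hydroxyl of 16 are joined, with loss of the elements of hydration, into the enol ether 15. The ketone carbon becomes chromene C2 and the C4 oxygen becomes the ring oxygen. This stores the ketone at its final oxidation level inside a ring, so no oxidation or reduction is needed to reveal it. The forward reaction is a plain enol ether hydrolysis.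

**15 from 14.** The C2=C3 double bond of 15 is moved to C3=C4, giving the 2H-chromene 14. No skeletal bond changes. The purpose is to reach the chromene isomer that pericyclic chemistry makes directly. The forward step must move the double bond into conjugation with the ring oxygen and the pyrrole.

**14 from 10.** Two bonds of 14 are cut. The ring O–C2 bond opens by retro-6π electrocyclization to the ortho-quinone methide 13, which is the hydrogen-shift isomer of the allenyl phenol 12. The bond from arene C3 to chromene C4 is then cut by a retro-[3,3] shift through the dienone 11, giving the aryl propargyl ether 10. This is the place to cut because the hard bond, the C–C bond at the crowded C3, is then made intramolecularly from an oxygen that is already there. All three chain carbons and the second pyrrole arrive in one piece. The forward reaction has to send the shift to C3 and not to C5.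

**10 from 4 and 9.** The ether C–O bond is cut to the phenol 4 and the racemic propargylic alcohol 9. Of the three acidic sites in 4, only the C4 hydroxyl must react, so the forward step is a Mitsunobu etherification, which selects the most acidic and unchelated hydroxyl.

**4 from 2 and 3, and 2 from 1.** The bond from arene C1 to the ketone carbon is cut, giving resorcinol 3 and the acid chloride 2 made from the acid 1. Both chlorine atoms of this pyrrole are bought with 1. The forward Friedel–Crafts acylation puts the acyl group at the resorcinol position that is ortho to one hydroxyl and para to the other.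

**9 from 7 and 8, and 7 from 6 from 5.** The bond between the carbinol carbon and the alkyne is cut to the aldehyde 7 and ethynylmagnesium bromide 8. Aldehyde 7 comes from 6 by N-sulfonylation, and 6 from pyrrole-2-carbaldehyde 5 by electrophilic dichlorination. The chlorines are thus introduced on a small, simple pyrrole before any valuable bond exists.

## Alternatives that were turned down

Alternative 1: Both pyrrole C2–carbonyl bonds and all four C–Cl bonds are disconnected.
- Forward key step: both amide groups of the bis(dimethylamide) A2 would be activated as chloroiminium ions under Vilsmeier–Haack conditions. Each would acylate 1H-pyrrole A3 at C2, and hydrolysis would give the diketone A1. Fourfold chlorination and cleavage of two methyl ethers would follow.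
- For: A3 is cheap, two C–C bonds form in one operation, and the acylation of A3 by aryl amide chloroiminium ions is dependable. On these points it is stronger than the chosen route, which needs two separately prepared dichloropyrrole components.
- Against:
  - The two amides of A2 differ. The aliphatic one has α-hydrogens and its chloroiminium ion can lose a proton to an α-chloroenamine. The aromatic one is hindered by an ortho methoxy group. The two-directional step is therefore two different reactions.
  - After A1, four chlorinations must go only to C4 and C5 of two pyrroles. The dimethoxyarene with its open C5 and the enolizable CH2 beside the alkyl ketone would compete for electrophilic chlorine.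
  - The final Lewis-acid ether cleavage is easy for the C2 ether next to the ketone and hard for the C4 ether.
  - A2 itself needs the three-carbon chain at C3 of a 2,6-dimethoxybenzoic acid derivative, so the central placement problem is only moved.
- Comparison: the chosen route fixes every chlorine by construction (bought in 1, or set on the simple aldehyde 5), has no phenol protecting group to remove, and solves the C3 placement with the Claisen rearrangement.

Alternative 2: The benzene ring is disconnected at arene bonds C5–C6 and C3–C4.
- Forward key step: the electron-rich alkene 1,1-dimethoxyethene A6 would add across C6 and C3 of the 3-alkyl-5-aroyl-4-methoxy-2-pyranone A5. Decarboxylative cycloreversion and loss of one methoxy group would leave the fully protected target A4.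
- For: all four arene substituents are placed by the pyranone, so no C3 against C5 question arises. On regiochemical certainty it is stronger than the chosen route, which depends on a directing effect.
- Against:
  - A5 is a 3,4,5-trisubstituted pyranone that already carries both protected dichloropyrrolyl ketones and needs a long synthesis of its own.
  - Its 4-methoxy group is a donor that works against the inverse electron demand, and its alkyl-bearing C3 is the hindered terminus that must bond to the acetal carbon of A6.
  - The two ketones of A5 offer A6 other acceptors, so addition without ring closure may compete.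
  - After the key step, A4 still carries four protecting groups (two SEM groups and two methyl ethers) that need fluoride or acid and a strong Lewis acid.
- Comparison: the chosen route buys the arene as 3, uses a single protecting group that falls to mild base, and reaches 17 in ten steps.

Alternative 3: The benzene ring is disconnected at arene bonds C5–C6 and C1–C2.
- Forward key step: the bis(silyloxy)diene A8 and the N-Boc pyrrolyl ynone A9 would combine in a Diels–Alder reaction, with the nucleophilic CH2 terminus of A8 bonding to the alkyne terminus of A9. Loss of the ethoxy group on acidic work-up would give the resorcinol ester A7.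
- For: A7 has both hydroxyls free, the aroyl group at C1 and the chain at C3, all set by the polarity of the two partners. On not needing any phenol deprotection it equals the chosen route, and on the certainty of the C3 placement it is stronger.
- Against:
  - A7 carries an ester where 17 has the second pyrrolyl ketone. Making that ketone late needs either a metallated 4,5-dichloropyrrole, where halogen–metal exchange competes, or acylation of A3 followed by chlorination in the presence of a free resorcinol.
  - A8 has a fully substituted ketene acetal terminus and is hindered and hydrolytically fragile.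
  - The Boc group on the acylpyrrole of A9 is labile, and A9 is a reactive Michael acceptor that can stop at the open-chain adduct.
- Comparison: in the chosen route both dichloropyrrole units are complete before the key step, and the second ketone is carried as chromene C2 at the right oxidation level. After the key step only an isomerization, a hydrolysis and a desulfonylation remain.

Key step: step 7

## Route

Step 1
Reactants: 1 4,5-dichloro-1H-pyrrole-2-carboxylic acid
Product: 2 4,5-dichloro-1H-pyrrole-2-carbonyl chloride
Conditions: (COCl)2, cat. DMF, CH2Cl2, 0 °C → rt; concentrate and use crude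
Reagents that add atoms: oxalyl chloride, O=C(Cl)C(=O)Cl
Why: Standard acid chloride formation through the chloroiminium species from DMF; the pyrrole ring is deactivated by two chlorines and the carbonyl group, so neither ring substitution nor N-acylation should compete at this temperature.

Step 2
Reactants: 2 4,5-dichloro-1H-pyrrole-2-carbonyl chloride; 3 resorcinol
Product: 4 (4,5-dichloro-1H-pyrrol-2-yl)(2,4-dihydroxyphenyl)methanone
Conditions: AlCl3 (3 equiv), 1,2-dichloroethane, 0 → 60 °C; then ice/aq. HCl
Reagents that add atoms: none
Why: Friedel–Crafts acylation of resorcinol goes to the position ortho to one hydroxyl and para to the other and not to the crowded carbon between them; the product ketone is deactivated and held as an aluminium chelate, which should stop a second acylation.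

Step 3
Reactants: 5 1H-pyrrole-2-carbaldehyde
Product: 6 4,5-dichloro-1H-pyrrole-2-carbaldehyde
Conditions: SO2Cl2 (2.1 equiv), Et2O, 0 °C → rt
Reagents that add atoms: sulfuryl chloride, O=S(=O)(Cl)Cl
Why: Electrophilic chlorination of a 2-acylpyrrole; the formyl group deactivates C3, so the first chlorine enters at C4 or C5 and the second at the other of these, and both paths meet in the 4,5-dichloride, the pattern known for 2-acylpyrroles with this reagent.

Step 4
Reactants: 6 4,5-dichloro-1H-pyrrole-2-carbaldehyde
Product: 7 4,5-dichloro-1-(4-methylbenzenesulfonyl)-1H-pyrrole-2-carbaldehyde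
Conditions: NaH, THF, 0 °C; then TsCl, 0 °C → rt
Reagents that add atoms: 4-methylbenzenesulfonyl chloride (TsCl), Cc1ccc(cc1)S(=O)(=O)Cl
Why: N-Sulfonylation of the sodium salt of an acidic pyrrole; the sulfonyl group is chosen because it removes electron density from the ring, which is what later holds the propargylic ether together in the key step.

Step 5
Reactants: 7 4,5-dichloro-1-(4-methylbenzenesulfonyl)-1H-pyrrole-2-carbaldehyde; 8 ethynylmagnesium bromide
Product: 9 rac-1-[4,5-dichloro-1-(4-methylbenzenesulfonyl)-1H-pyrrol-2-yl]prop-2-yn-1-ol (racemic)
Conditions: 8 (0.5 M in THF, 1.2 equiv), THF, −78 → 0 °C; aq. NH4Cl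
Reagents that add atoms: none
Why: Grignard 1,2-addition to an electron-poor heteroaryl aldehyde; the low temperature should keep the acetylide away from the sulfonyl sulfur, and the new carbinol centre is formed racemic on purpose because it is erased in step 7.

Step 6
Reactants: 4 (4,5-dichloro-1H-pyrrol-2-yl)(2,4-dihydroxyphenyl)methanone; 9 rac-1-[4,5-dichloro-1-(4-methylbenzenesulfonyl)-1H-pyrrol-2-yl]prop-2-yn-1-ol
Product: 10 rac-(4,5-dichloro-1H-pyrrol-2-yl)[4-({1-[4,5-dichloro-1-(4-methylbenzenesulfonyl)-1H-pyrrol-2-yl]prop-2-yn-1-yl}oxy)-2-hydroxyphenyl]methanone (racemic)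
Conditions: PPh3, DIAD, THF, 0 °C → rt
Reagents that add atoms: none
Why: Mitsunobu etherification, an SN2 displacement at the carbinol carbon with inversion (of no consequence for racemic material); the C4 hydroxyl, para to the ketone, is the most acidic site of 4 and is the one deprotonated and alkylated, while the C2 hydroxyl is held in the hydrogen bond to the carbonyl group and the pyrrole N–H is less acidic than the phenol.

Step 7
Reactants: 10 rac-(4,5-dichloro-1H-pyrrol-2-yl)[4-({1-[4,5-dichloro-1-(4-methylbenzenesulfonyl)-1H-pyrrol-2-yl]prop-2-yn-1-yl}oxy)-2-hydroxyphenyl]methanone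
Product: 14 rac-(4,5-dichloro-1H-pyrrol-2-yl){2-[4,5-dichloro-1-(4-methylbenzenesulfonyl)-1H-pyrrol-2-yl]-5-hydroxy-2H-chromen-6-yl}methanone, via allenyl dienone 11 (not isolated), via allenyl phenol 12 (not isolated), via ortho-quinone methide 13 (not isolated)
Conditions: 1,2-dichlorobenzene (degassed, 0.05 M), 150–170 °C, sealed tube
Reagents that add atoms: none
Why: Heating should start an aromatic propargyl Claisen rearrangement: a concerted suprafacial [3,3] shift through a six-membered transition state joins the alkyne terminus to arene C3 and breaks the O–CH bond, giving the allenyl dienone 11, which enolizes to the allenyl phenol 12. A 1,5-hydrogen shift from the restored C4 hydroxyl to the central allene carbon then gives the ortho-quinone methide 13, and a thermal disrotatory oxa-6π electrocyclization forms the O–C2 bond and closes the one new ring, the pyran ring of 14. The closest known reaction type is the thermal conversion of aryl propargyl ethers into 2H-chromenes, which for 4-propargyloxy-2-hydroxyaryl ketones is known to give the angular chromene. The selectivity needed is arene C3 against C5: the hydrogen bond between the C2 hydroxyl and the ketone favours the bond arrangement with a C1=C2 double bond in the chelate ring, which leaves C3–C4 as the bond with double-bond character next to the ether oxygen, so the shift should use C3. The sulfonyl group and the two chlorines make the pyrrole electron-poor and so should suppress heterolysis of the O–CH bond, the main competitor of the concerted path. The new stereocentre at chromene C2 forms in the ring closure, but the material is racemic and the centre is removed in step 8, so no control is needed. Ring closure through the C2 oxygen instead would cost nothing, because both oxygens are free hydroxyls again after step 9.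

Step 8
Reactants: 14 rac-(4,5-dichloro-1H-pyrrol-2-yl){2-[4,5-dichloro-1-(4-methylbenzenesulfonyl)-1H-pyrrol-2-yl]-5-hydroxy-2H-chromen-6-yl}methanone
Product: 15 (4,5-dichloro-1H-pyrrol-2-yl){2-[4,5-dichloro-1-(4-methylbenzenesulfonyl)-1H-pyrrol-2-yl]-5-hydroxy-4H-chromen-6-yl}methanone
Conditions: RuHCl(CO)(PPh3)3 (5–10 mol%), toluene, 100 °C
Reagents that add atoms: none
Why: A 2H-chromene is a cyclic allyl aryl ether, and ruthenium hydride catalysed isomerization of allyl ethers to enol ethers (hydrometalation placing ruthenium at C3, then β-hydride elimination of the C2–H) should move the double bond from C3=C4 to C2=C3. The driving force is a trisubstituted double bond conjugated with the ring oxygen and the pyrrole, and the hydride should add on the face away from the bulky sulfonylpyrrole, which is the face that carries the C2–H.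

Step 9
Reactants: 15 (4,5-dichloro-1H-pyrrol-2-yl){2-[4,5-dichloro-1-(4-methylbenzenesulfonyl)-1H-pyrrol-2-yl]-5-hydroxy-4H-chromen-6-yl}methanone
Product: 16 3-[3-(4,5-dichloro-1H-pyrrole-2-carbonyl)-2,6-dihydroxyphenyl]-1-[4,5-dichloro-1-(4-methylbenzenesulfonyl)-1H-pyrrol-2-yl]propan-1-one
Conditions: 2 M aq. HCl, THF, 50 °C
Reagents that add atoms: water, O
Why: Acid-catalysed enol ether hydrolysis: protonation at C3 gives an oxocarbenium ion at C2, water adds, and the hemiketal opens to the ketone and the C4 phenol; the sulfonamide, the C–Cl bonds and the diaryl ketone are inert to aqueous acid.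

Step 10
Reactants: 16 3-[3-(4,5-dichloro-1H-pyrrole-2-carbonyl)-2,6-dihydroxyphenyl]-1-[4,5-dichloro-1-(4-methylbenzenesulfonyl)-1H-pyrrol-2-yl]propan-1-one
Product: 17 dihydrotetrachlorizine, 3-[3-(4,5-dichloro-1H-pyrrole-2-carbonyl)-2,6-dihydroxyphenyl]-1-(4,5-dichloro-1H-pyrrol-2-yl)propan-1-one
Conditions: NaOH (5 equiv), MeOH/THF/H2O, 0 °C → rt; then aq. HCl to pH 3
Reagents that add atoms: none
Why: Hydroxide attacks the sulfonyl sulfur and expels the pyrrolide, which is a good leaving group now that the ring carries an acyl group and two chlorines; the phenols are only deprotonated and return on acidification, and no reducing agent meets the C–Cl bonds.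

## Compound list

1 | 4,5-dichloro-1H-pyrrole-2-carboxylic acid | OC(=O)c1cc(Cl)c(Cl)[nH]1 | starting material
2 | 4,5-dichloro-1H-pyrrole-2-carbonyl chloride | ClC(=O)c1cc(Cl)c(Cl)[nH]1 | intermediate
3 | resorcinol (benzene-1,3-diol) | Oc1cccc(O)c1 | starting material
4 | (4,5-dichloro-1H-pyrrol-2-yl)(2,4-dihydroxyphenyl)methanone | O=C(c1ccc(O)cc1O)c1cc(Cl)c(Cl)[nH]1 | intermediate
5 | 1H-pyrrole-2-carbaldehyde | O=Cc1ccc[nH]1 | starting material
6 | 4,5-dichloro-1H-pyrrole-2-carbaldehyde | O=Cc1cc(Cl)c(Cl)[nH]1 | intermediate
7 | 4,5-dichloro-1-(4-methylbenzenesulfonyl)-1H-pyrrole-2-carbaldehyde | O=Cc1cc(Cl)c(Cl)n1S(=O)(=O)c1ccc(C)cc1 | intermediate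
8 | ethynylmagnesium bromide | C#C[Mg]Br | starting material
9 | rac-1-[4,5-dichloro-1-(4-methylbenzenesulfonyl)-1H-pyrrol-2-yl]prop-2-yn-1-ol (racemic; R enantiomer drawn) | C#C[C@@H](O)c1cc(Cl)c(Cl)n1S(=O)(=O)c1ccc(C)cc1 | intermediate
10 | rac-(4,5-dichloro-1H-pyrrol-2-yl)[4-({1-[4,5-dichloro-1-(4-methylbenzenesulfonyl)-1H-pyrrol-2-yl]prop-2-yn-1-yl}oxy)-2-hydroxyphenyl]methanone (racemic; S enantiomer drawn) | C#C[C@H](Oc1ccc(C(=O)c2cc(Cl)c(Cl)[nH]2)c(O)c1)c1cc(Cl)c(Cl)n1S(=O)(=O)c1ccc(C)cc1 | intermediate
11 | 4-(4,5-dichloro-1H-pyrrole-2-carbonyl)-6-{3-[4,5-dichloro-1-(4-methylbenzenesulfonyl)-1H-pyrrol-2-yl]propa-1,2-dien-1-yl}-5-hydroxycyclohexa-2,4-dien-1-one (transient; stereoisomers not specified) | O=C1C=CC(C(=O)c2cc(Cl)c(Cl)[nH]2)=C(O)C1C=C=Cc1cc(Cl)c(Cl)n1S(=O)(=O)c1ccc(C)cc1 | intermediate (not isolated)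
12 | (4,5-dichloro-1H-pyrrol-2-yl)(3-{3-[4,5-dichloro-1-(4-methylbenzenesulfonyl)-1H-pyrrol-2-yl]propa-1,2-dien-1-yl}-2,4-dihydroxyphenyl)methanone (transient; racemic allene) | O=C(c1ccc(O)c(C=C=Cc2cc(Cl)c(Cl)n2S(=O)(=O)c2ccc(C)cc2)c1O)c1cc(Cl)c(Cl)[nH]1 | intermediate (not isolated)
13 | 4-(4,5-dichloro-1H-pyrrole-2-carbonyl)-6-{3-[4,5-dichloro-1-(4-methylbenzenesulfonyl)-1H-pyrrol-2-yl]prop-2-en-1-ylidene}-5-hydroxycyclohexa-2,4-dien-1-one (transient; double-bond geometry not specified) | O=C1C=CC(C(=O)c2cc(Cl)c(Cl)[nH]2)=C(O)C1=CC=Cc1cc(Cl)c(Cl)n1S(=O)(=O)c1ccc(C)cc1 | intermediate (not isolated)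
14 | rac-(4,5-dichloro-1H-pyrrol-2-yl){2-[4,5-dichloro-1-(4-methylbenzenesulfonyl)-1H-pyrrol-2-yl]-5-hydroxy-2H-chromen-6-yl}methanone (racemic; S enantiomer drawn) | O=C(c1ccc2c(c1O)C=C[C@@H](c1cc(Cl)c(Cl)n1S(=O)(=O)c1ccc(C)cc1)O2)c1cc(Cl)c(Cl)[nH]1 | intermediate
15 | (4,5-dichloro-1H-pyrrol-2-yl){2-[4,5-dichloro-1-(4-methylbenzenesulfonyl)-1H-pyrrol-2-yl]-5-hydroxy-4H-chromen-6-yl}methanone | O=C(c1ccc2c(c1O)CC=C(c1cc(Cl)c(Cl)n1S(=O)(=O)c1ccc(C)cc1)O2)c1cc(Cl)c(Cl)[nH]1 | intermediate
16 | 3-[3-(4,5-dichloro-1H-pyrrole-2-carbonyl)-2,6-dihydroxyphenyl]-1-[4,5-dichloro-1-(4-methylbenzenesulfonyl)-1H-pyrrol-2-yl]propan-1-one | O=C(CCc1c(O)ccc(C(=O)c2cc(Cl)c(Cl)[nH]2)c1O)c1cc(Cl)c(Cl)n1S(=O)(=O)c1ccc(C)cc1 | intermediate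
17 | dihydrotetrachlorizine, 3-[3-(4,5-dichloro-1H-pyrrole-2-carbonyl)-2,6-dihydroxyphenyl]-1-(4,5-dichloro-1H-pyrrol-2-yl)propan-1-one | O=C(CCc1c(O)ccc(C(=O)c2cc(Cl)c(Cl)[nH]2)c1O)c1cc(Cl)c(Cl)[nH]1 | target

## Step count and least certain steps

Total step count: 10. Longest linear sequence: 8 steps (steps 3, 4, 5, 6, 7, 8, 9 and 10, from 5 to 17). The branch from 1 takes two steps (1 and 2) and joins at step 6.

**Step 7 (key step).** Three processes could spoil it. The [3,3] shift could go to C5 instead of C3 if the chelate does not fix the bonds strongly enough at 150–170 °C. The secondary heteroaryl-substituted ether could cleave heterolytically before it rearranges. The allenyl phenol could close by 5-exo addition of the hydroxyl to the allene instead of passing through the hydrogen shift and the 6π closure.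
Fallback: it sets out from 7 and 4 and comes back to the route at 14, passing by 9 and 10. Aldehyde 7 would be homologated by a Wittig reaction with Ph3P=CHCHO (toluene, 80 °C) to the enal (E)-3-[4,5-dichloro-1-(4-methylbenzenesulfonyl)-1H-pyrrol-2-yl]prop-2-enal F1. F1 would then be condensed with 4 under ethylenediammonium diacetate catalysis in refluxing xylene, the chromenylation of a resorcinol with an enal. Knoevenagel-type attack of arene C3 on the aldehyde carbon and loss of water lead to the same ortho-quinone methide 13, which closes to 14. Here the C3–C bond comes from electrophilic substitution of the resorcinol and not from a sigmatropic shift, so the thermal behaviour of the ether no longer matters.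

**Step 8.** The hydride could add with ruthenium at the benzylic C4, from which only the reverse reaction is possible. The chelating hydroxy ketone or the pyrrole N–H could bind the catalyst. The equilibrium could also be less one-sided than conjugation suggests. A first change of conditions would be prototropic isomerization with KOt-Bu in DMSO, which risks attack on the sulfonamide.
Fallback: it sets out from 14 and comes back at 15 by an oxidation–reduction relay. Hydride abstraction from C2 with Ph3CBF4 in MeCN would give the aromatic salt 6-(4,5-dichloro-1H-pyrrole-2-carbonyl)-2-[4,5-dichloro-1-(4-methylbenzenesulfonyl)-1H-pyrrol-2-yl]-5-hydroxychromenylium tetrafluoroborate F2. A Hantzsch ester (diethyl 2,6-dimethyl-1,4-dihydropyridine-3,5-dicarboxylate) in CH2Cl2 would then deliver hydride to C4, the γ-position of the pyrylium ring and remote from the bulky substituent at C2, to give 15.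

**Step 6.** Alkylation at the acidic pyrrole nitrogen of 4 could compete with O-alkylation. Attack at the alkyne terminus (SN2′) could give an allenyl ether. The sulfonyl group next to the carbinol carbon could slow the displacement so that elimination or reduction of the azodicarboxylate adduct takes over.
Fallback: it sets out from 9 and 4 and comes back at 10. Alcohol 9 would be converted with ClCO2Me and pyridine (CH2Cl2, 0 °C) into rac-1-[4,5-dichloro-1-(4-methylbenzenesulfonyl)-1H-pyrrol-2-yl]prop-2-yn-1-yl methyl carbonate F3. F3 would be coupled with 4 by copper-catalysed propargylic etherification (Cu(MeCN)4PF6, i-Pr2NEt, MeCN, 0 °C). In this reaction a copper acetylide loses the carbonate to give a copper allenylidene, which the phenoxide attacks at the propargylic carbon. This reaction type is selective for the propargylic position of terminal alkynes and uses the phenol as its salt, which again favours the C4 oxygen.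

**Step 3.** The chlorination could stop at mixtures of mono-, di- and trichlorides that are hard to separate, and the formyl group could suffer under the reagent.
Fallback: it sets out from 2 and comes back at 7, so that all chlorines come from 1. Acid chloride 2 would be treated with MeNH(OMe)·HCl and Et3N (CH2Cl2, 0 °C) to give 4,5-dichloro-N-methoxy-N-methyl-1H-pyrrole-2-carboxamide F4. Sulfonylation with NaH and TsCl in THF would give 4,5-dichloro-N-methoxy-N-methyl-1-(4-methylbenzenesulfonyl)-1H-pyrrole-2-carboxamide F5. Reduction of F5 with i-Bu2AlH (THF, −78 °C) through the stable chelated tetrahedral intermediate would release 7 on aqueous work-up.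

## Further compounds

F1 | step 7 | (E)-3-[4,5-dichloro-1-(4-methylbenzenesulfonyl)-1H-pyrrol-2-yl]prop-2-enal | O=C/C=C/c1cc(Cl)c(Cl)n1S(=O)(=O)c1ccc(C)cc1
F2 | step 8 | 6-(4,5-dichloro-1H-pyrrole-2-carbonyl)-2-[4,5-dichloro-1-(4-methylbenzenesulfonyl)-1H-pyrrol-2-yl]-5-hydroxychromenylium tetrafluoroborate | O=C(c1ccc2[o+]c(ccc2c1O)-c1cc(Cl)c(Cl)n1S(=O)(=O)c1ccc(C)cc1)c1cc(Cl)c(Cl)[nH]1.F[B-](F)(F)F
F3 | step 6 | rac-1-[4,5-dichloro-1-(4-methylbenzenesulfonyl)-1H-pyrrol-2-yl]prop-2-yn-1-yl methyl carbonate (racemic; one enantiomer drawn) | C#C[C@@H](OC(=O)OC)c1cc(Cl)c(Cl)n1S(=O)(=O)c1ccc(C)cc1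
F4 | step 3 | 4,5-dichloro-N-methoxy-N-methyl-1H-pyrrole-2-carboxamide | CON(C)C(=O)c1cc(Cl)c(Cl)[nH]1
F5 | step 3 | 4,5-dichloro-N-methoxy-N-methyl-1-(4-methylbenzenesulfonyl)-1H-pyrrole-2-carboxamide | CON(C)C(=O)c1cc(Cl)c(Cl)n1S(=O)(=O)c1ccc(C)cc1
A1 | alternative 1 | 3-[2,6-dimethoxy-3-(1H-pyrrole-2-carbonyl)phenyl]-1-(1H-pyrrol-2-yl)propan-1-one | COc1ccc(C(=O)c2ccc[nH]2)c(OC)c1CCC(=O)c1ccc[nH]1
A2 | alternative 1 | 3-[3-(dimethylcarbamoyl)-2,6-dimethoxyphenyl]-N,N-dimethylpropanamide | COc1ccc(C(=O)N(C)C)c(OC)c1CCC(=O)N(C)C
A3 | alternative 1 | 1H-pyrrole | c1cc[nH]c1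
A4 | alternative 2 | 3-[3-(4,5-dichloro-1-{[2-(trimethylsilyl)ethoxy]methyl}-1H-pyrrole-2-carbonyl)-2,6-dimethoxyphenyl]-1-(4,5-dichloro-1-{[2-(trimethylsilyl)ethoxy]methyl}-1H-pyrrol-2-yl)propan-1-one | COc1ccc(C(=O)c2cc(Cl)c(Cl)n2COCC[Si](C)(C)C)c(OC)c1CCC(=O)c1cc(Cl)c(Cl)n1COCC[Si](C)(C)C
A5 | alternative 2 | 5-(4,5-dichloro-1-{[2-(trimethylsilyl)ethoxy]methyl}-1H-pyrrole-2-carbonyl)-3-[3-(4,5-dichloro-1-{[2-(trimethylsilyl)ethoxy]methyl}-1H-pyrrol-2-yl)-3-oxopropyl]-4-methoxy-2H-pyran-2-one | COc1c(CCC(=O)c2cc(Cl)c(Cl)n2COCC[Si](C)(C)C)c(=O)occ1C(=O)c1cc(Cl)c(Cl)n1COCC[Si](C)(C)C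
A6 | alternative 2 | 1,1-dimethoxyethene | C=C(OC)OC
A7 | alternative 3 | ethyl 3-{3-[1-(tert-butoxycarbonyl)-4,5-dichloro-1H-pyrrole-2-carbonyl]-2,6-dihydroxyphenyl}propanoate | CCOC(=O)CCc1c(O)ccc(C(=O)c2cc(Cl)c(Cl)n2C(=O)OC(C)(C)C)c1O
A8 | alternative 3 | ethyl 4-[ethoxy(trimethylsilyloxy)methylidene]-5-(trimethylsilyloxy)hex-5-enoate | C=C(O[Si](C)(C)C)C(CCC(=O)OCC)=C(OCC)O[Si](C)(C)C
A9 | alternative 3 | tert-butyl 2,3-dichloro-5-(prop-2-ynoyl)-1H-pyrrole-1-carboxylate | C#CC(=O)c1cc(Cl)c(Cl)n1C(=O)OC(C)(C)C
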